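The diaryl ether bond between the A-ring oxygen (flanked by the formyl- and lactone-bearing carbons) and C7 of the chromanone B ring is the strategic disconnection. The key step, an intramolecular Ullmann etherification of a bromo-depside, closes the seven-membered 1,4-dioxepinone ring in one operation. It exploits two features of the B ring: C7 is para to the chromanone C4 carbonyl (activated C–Br) and ortho to the ester-bearing C6, so the aryl ester holds the A-ring phenol over the bromide. The precursor is the ester of 4-O-benzylhaematommic acid with 7-bromo-6-hydroxy-8-methoxy-2,2,5-trimethylchroman-4-one; the bromine, installed at the quinone stage, also blocks that carbon during the chromanone annulation.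

Key step: step 8

Remark on the chemistry: the target has no stereogenic centre or axis, so it is a single achiral compound and no stereocontrol is required.

**Step 1**
Reactants: 1 2-methoxy-5-methylphenol
Product: 2 2-methoxy-5-methyl-1,4-benzoquinone
Conditions: (KSO3)2NO (2.2 equiv), KH2PO4, H2O/acetone, rt
Reagents that add atoms: Fremy's salt (potassium nitrosodisulfonate), [K+].[K+].[O]N(S(=O)(=O)[O-])S(=O)(=O)[O-]
Why: Teuber oxidation: Fremy's radical oxidises the phenol to its phenoxyl radical and a second equivalent delivers oxygen to the free para carbon, which should give the p-quinone without touching the methoxy or methyl group.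

**Step 2**
Reactants: 2 2-methoxy-5-methyl-1,4-benzoquinone
Product: 4 3-bromo-2-methoxy-5-methylbenzene-1,4-diol, via 3-bromo-2-methoxy-5-methyl-1,4-benzoquinone 3 (not isolated)
Conditions: Br2, NaOAc, AcOH, rt; then aq. Na2S2O4, EtOAc
Reagents that add atoms: bromine, BrBr
Why: Electrophilic bromination of a 2-methoxyquinone by addition–elimination: bromine should attack the electron-rich enol-ether carbon C3 rather than the methyl-substituted alkene, acetate removes HBr, and dithionite reduction then gives a hydroquinone whose only free ring position is C6.

**Step 3**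
Reactants: 4 3-bromo-2-methoxy-5-methylbenzene-1,4-diol; 5 3-methylbut-2-enoic acid (3,3-dimethylacrylic acid)
Product: 6 7-bromo-6-hydroxy-8-methoxy-2,2,5-trimethylchroman-4-one
Conditions: P2O5/MeSO3H (Eaton's reagent), 70 °C, N2
Reagents that add atoms: none
Why: Friedel–Crafts acylation followed by intramolecular oxa-Michael addition (the classical phenol/3,3-dimethylacrylic acid chromanone annulation): the acylium can enter only at C6, the single unsubstituted carbon, and only the adjacent C1 hydroxyl can close the pyranone ring, so the bromine ends up at C7 and the free hydroxyl at C6 of the chromanone.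

**Step 4**
Reactants: 7 methyl 2,4-dihydroxy-6-methylbenzoate (methyl orsellinate)
Product: 8 methyl 3-formyl-2,4-dihydroxy-6-methylbenzoate (methyl haematommate)
Conditions: Cl2CHOMe, TiCl4, CH2Cl2, 0 °C to rt; then aq. HCl
Reagents that add atoms: dichloromethyl methyl ether, COC(Cl)Cl; water, O
Why: Rieche formylation: titanium bound to the phenolic oxygens should deliver the electrophile to C3, the carbon between the two hydroxyls that both activate it, and hydrolysis of the chloro ether gives the aldehyde (a minor C5 isomer, if formed, would be removed by chromatography).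

**Step 5**
Reactants: 8 methyl 3-formyl-2,4-dihydroxy-6-methylbenzoate
Product: 9 methyl 4-(benzyloxy)-3-formyl-2-hydroxy-6-methylbenzoate
Conditions: BnBr (1.05 equiv), K2CO3, acetone, 40 °C
Reagents that add atoms: benzyl bromide, BrCc1ccccc1
Why: Williamson ether synthesis: the 2-OH is buried between the ester and formyl groups and hydrogen-bonded to the ester carbonyl, so one equivalent of benzyl bromide should alkylate the more accessible 4-OH.

**Step 6**
Reactants: 9 methyl 4-(benzyloxy)-3-formyl-2-hydroxy-6-methylbenzoate
Product: 10 4-(benzyloxy)-3-formyl-2-hydroxy-6-methylbenzoic acid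
Conditions: KOH, DMSO/H2O, 70 °C; then aq. HCl
Reagents that add atoms: potassium hydroxide, [K+].[OH-] (oxygen of the new CO2H by acyl–oxygen cleavage)
Why: Saponification of a hindered methyl salicylate with poorly solvated hydroxide in aqueous DMSO; the benzyl ether is inert to base and the ortho-phenoxide should shield the non-enolisable aldehyde from Cannizzaro disproportionation.

**Step 7**
Reactants: 10 4-(benzyloxy)-3-formyl-2-hydroxy-6-methylbenzoic acid; 6 7-bromo-6-hydroxy-8-methoxy-2,2,5-trimethylchroman-4-one
Product: 11 7-bromo-8-methoxy-2,2,5-trimethyl-4-oxochroman-6-yl 4-(benzyloxy)-3-formyl-2-hydroxy-6-methylbenzoate (the bromo-depside)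
Conditions: (CF3CO)2O, toluene, rt
Reagents that add atoms: none
Why: Trifluoroacetic anhydride-mediated esterification through the mixed anhydride (acylium-like) of the 2,6-disubstituted benzoic acid, a standard method for hindered depsides; 6 has a single free hydroxyl and the chelated 2-OH of 10 is a poor nucleophile, so only the desired aryl ester should form.

**Step 8**
Reactants: 11 bromo-depside
Product: 12 protected depsidone (the target carrying a benzyl ether on the A-ring hydroxyl and a methyl ether on the B-ring hydroxyl)
Conditions: CuI (20 mol%), N,N-dimethylglycine (40 mol%), Cs2CO3 (2 equiv), 4 Å MS, 1,4-dioxane (0.01 M), 100 °C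
Reagents that add atoms: none
Why: Cs2CO3 deprotonates the only free phenol (A-ring C2–OH, acidified by the flanking formyl and ester groups), the copper(I) phenoxide inserts into the C7–Br bond of the chromanone ring, which is activated by the para C4 ketone, and C–O reductive elimination releases the diaryl ether. The closest known reaction type is the ligand-accelerated Ullmann diaryl ether synthesis, here run intramolecularly. The seven-membered 1,4-dioxepinone ring closes by attack of the tethered oxygen on the aryl carbon ortho to the ester oxygen, a closure templated by the pre-formed aryl ester. No stereocentre is formed. The step needs intramolecular O-arylation to win over intermolecular coupling, ester cleavage and Smiles rearrangement; this should be secured by high dilution, the single free OH (the other two are benzylated and methylated), anhydrous carbonate with molecular sieves, and the fact that the ester-bearing C6 is meta to the ketone on an electron-rich ring and so is not activated for ipso attack.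

**Step 9**
Reactants: 12 protected depsidone
Product: 13 target depsidone CNP0271978.0
Conditions: BBr3, CH2Cl2, −78 to 0 °C; then H2O
Reagents that add atoms: none
Why: Lewis-acid ether cleavage with BBr3: the benzyl ether (chelation to the ortho formyl group) and the methyl ether flanked by two oxygens carry the most basic ether oxygens, whereas the lactone, the diaryl ether and the vinylogous-ester-like chromanone oxygen should survive at or below 0 °C, and neither ring offers a site for Friedel–Crafts benzylation.

**Compound list**
1 | 2-methoxy-5-methylphenol | COc1ccc(C)cc1O | starting material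
2 | 2-methoxy-5-methyl-1,4-benzoquinone | COC1=CC(=O)C(C)=CC1=O | intermediate
3 | 3-bromo-2-methoxy-5-methyl-1,4-benzoquinone | COC1=C(Br)C(=O)C(C)=CC1=O | intermediate (not isolated)
4 | 3-bromo-2-methoxy-5-methylbenzene-1,4-diol | COc1c(O)cc(C)c(O)c1Br | intermediate
5 | 3-methylbut-2-enoic acid (3,3-dimethylacrylic acid) | CC(C)=CC(=O)O | starting material
6 | 7-bromo-6-hydroxy-8-methoxy-2,2,5-trimethylchroman-4-one | CC1(C)CC(=O)c2c(C)c(O)c(Br)c(OC)c2O1 | intermediate
7 | methyl 2,4-dihydroxy-6-methylbenzoate (methyl orsellinate) | COC(=O)c1c(C)cc(O)cc1O | starting material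
8 | methyl 3-formyl-2,4-dihydroxy-6-methylbenzoate (methyl haematommate) | COC(=O)c1c(C)cc(O)c(C=O)c1O | intermediate
9 | methyl 4-(benzyloxy)-3-formyl-2-hydroxy-6-methylbenzoate | COC(=O)c1c(C)cc(OCc2ccccc2)c(C=O)c1O | intermediate
10 | 4-(benzyloxy)-3-formyl-2-hydroxy-6-methylbenzoic acid | OC(=O)c1c(C)cc(OCc2ccccc2)c(C=O)c1O | intermediate
11 | 7-bromo-8-methoxy-2,2,5-trimethyl-4-oxochroman-6-yl 4-(benzyloxy)-3-formyl-2-hydroxy-6-methylbenzoate (bromo-depside) | Cc1cc(OCc2ccccc2)c(C=O)c(O)c1C(=O)Oc1c(C)c2c(c(OC)c1Br)OC(C)(C)CC2=O | intermediate
12 | protected depsidone: target with the A-ring hydroxyl as benzyl ether and the B-ring hydroxyl as methyl ether | Cc1cc(OCc2ccccc2)c(C=O)c2c1C(=O)Oc1c(C)c3c(c(OC)c1O2)OC(C)(C)CC3=O | intermediate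
13 | target depsidone CNP0271978.0: 2,2-dimethylchroman-4-one-fused dibenzo[b,e][1,4]dioxepin-11-one with A-ring Me, OH and CHO and B-ring Me and OH | Cc1cc(O)c(C=O)c2c1C(=O)Oc1c(C)c3c(c(O)c1O2)OC(C)(C)CC3=O | target

**Step count**
Total steps: 9. Longest linear sequence: 6 steps (steps 1, 2, 3, 7, 8, 9; the A-ring branch, steps 4, 5, 6, 7, 8, 9, is equally long).

**Steps most likely to fail**

1. Step 8 (key ring closure). Base-induced cleavage of the aryl ester tether, or aldol chemistry at the chromanone methylene, may outrun a slow copper insertion at the doubly ortho-substituted bromide with a chelated, weakly nucleophilic phenol. The fallback forms the ether first and the lactone last; it sets out from 6 and 9 and comes back to the route at 12. Phenol 6 would be protected (MOMCl, i-Pr2NEt, CH2Cl2) as 7-bromo-8-methoxy-6-(methoxymethoxy)-2,2,5-trimethylchroman-4-one F1. Intermolecular Ullmann coupling of F1 with the 2-OH of 9 (CuI, picolinic acid, K3PO4, DMSO, 100 °C; no aryl ester is present at this stage) should give methyl 4-(benzyloxy)-3-formyl-2-{[8-methoxy-6-(methoxymethoxy)-2,2,5-trimethyl-4-oxochroman-7-yl]oxy}-6-methylbenzoate F2. Saponification (KOH, aq. DMSO) would give the corresponding benzoic acid F3, and MOM removal (HCl, THF/H2O) the hydroxy acid 4-(benzyloxy)-3-formyl-2-[(6-hydroxy-8-methoxy-2,2,5-trimethyl-4-oxochroman-7-yl)oxy]-6-methylbenzoic acid F4. Lactonisation of F4 (TFAA, toluene) should close the seven-membered ring to 12.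

2. Step 3 (chromanone annulation). Protodebromination or bromine migration in the strongly acidic medium, or C-alkylation of the ring by the protonated acrylic acid (leading to a dihydrocoumarin) instead of C-acylation, may erode the annulation. The fallback builds the ring in two stages; it sets out from 4 and comes back at 6. Fries-type C-acetylation of 4 at its only free position (AcOH, BF3·OEt2, 90 °C) should give 1-(4-bromo-2,5-dihydroxy-3-methoxy-6-methylphenyl)ethan-1-one F5. Kabbe condensation of F5 with acetone and pyrrolidine (toluene, reflux) would then build the 2,2-dimethylchroman-4-one 6.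

3. Step 7 (depside esterification). The phenol of 6, flanked by methyl and bromine, may fail to intercept the mixed anhydride, leaving the salicylic acid to self-condense. The fallback replaces electrophilic activation of the acid by nucleophilic opening of a benzodioxinone; it sets out from 10 (with 6) and comes back at 11. Acid 10 would be converted (acetone, TFAA, TFA) into its acetonide 7-(benzyloxy)-2,2,5-trimethyl-4-oxo-4H-1,3-benzodioxine-8-carbaldehyde F6. The sodium phenoxide of 6 (NaH, THF, 0 °C to rt) should open F6 at the carbonyl with loss of acetone, unveiling the A-ring 2-OH and giving 11 directly.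

**Further compounds**
F1 | step 8 | 7-bromo-8-methoxy-6-(methoxymethoxy)-2,2,5-trimethylchroman-4-one | COCOc1c(C)c2C(=O)CC(C)(C)Oc2c(OC)c1Br
F2 | step 8 | methyl 4-(benzyloxy)-3-formyl-2-{[8-methoxy-6-(methoxymethoxy)-2,2,5-trimethyl-4-oxochroman-7-yl]oxy}-6-methylbenzoate | COC(=O)c1c(C)cc(OCc2ccccc2)c(C=O)c1Oc1c(OCOC)c(C)c2C(=O)CC(C)(C)Oc2c1OC
F3 | step 8 | 4-(benzyloxy)-3-formyl-2-{[8-methoxy-6-(methoxymethoxy)-2,2,5-trimethyl-4-oxochroman-7-yl]oxy}-6-methylbenzoic acid | OC(=O)c1c(C)cc(OCc2ccccc2)c(C=O)c1Oc1c(OCOC)c(C)c2C(=O)CC(C)(C)Oc2c1OC
F4 | step 8 | 4-(benzyloxy)-3-formyl-2-[(6-hydroxy-8-methoxy-2,2,5-trimethyl-4-oxochroman-7-yl)oxy]-6-methylbenzoic acid | OC(=O)c1c(C)cc(OCc2ccccc2)c(C=O)c1Oc1c(O)c(C)c2C(=O)CC(C)(C)Oc2c1OC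
F5 | step 3 | 1-(4-bromo-2,5-dihydroxy-3-methoxy-6-methylphenyl)ethan-1-one | CC(=O)c1c(C)c(O)c(Br)c(OC)c1O
F6 | step 7 | 7-(benzyloxy)-2,2,5-trimethyl-4-oxo-4H-1,3-benzodioxine-8-carbaldehyde | Cc1cc(OCc2ccccc2)c(C=O)c2OC(C)(C)OC(=O)c12
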